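The cyclohexene ring (C3a, C4, C5, C6, C7, C7a; 2-benzofuran numbering, C4 = carbinol, C6 = quaternary carbon) is made from a cyclopentanone that already carries the C6/C7 stereodyad, set by an enantioselective Ireland–Claisen rearrangement of a geranyl ester and closed by hydroacylation. In the key step dibromocarbene adds to the kinetic silyl enol ether and the dibromocyclopropane opens, inserting C3a as a vinyl bromide between the carbonyl carbon C7a and C4. This exploits the pattern C4(O)–C3a(C)=C7a(C) of the tetrasubstituted alkene: alkenyllithium addition and oxidative transposition place the side chain on C7a and oxygen on C4, bromine is exchanged for C3, and oxa-Michael closure forms the dihydrofuran.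

Key step: step 7

Assumption: the (R,R) boron reagent with i-Pr2NEt/CH2Cl2 is taken to give the Z(O) ketene acetal and the (2S,3S) acid; if the opposite sense of induction is found, the (S,S) reagent is used and nothing else changes.

Abbreviations: TBS = tert-butyldimethylsilyl, TMS = trimethylsilyl, pin = pinacolato.

Step 1
Reactants: 1 geraniol; 2 3-(TBS-oxy)propanoic acid
Product: 3 geranyl 3-(TBS-oxy)propanoate
Conditions: DCC, DMAP (cat.), CH2Cl2, 0 °C → rt
Reagents that add atoms: none
Why: Steglich esterification of a primary allylic alcohol with an unhindered acid; no stereocentre is formed and the E-alkene is untouched.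

Step 2
Reactants: 3 geranyl 3-(TBS-oxy)propanoate
Product: 6 (2S,3S)-2-[(TBS-oxy)methyl]-3-ethenyl-3,7-dimethyloct-6-enoic acid, via boron ketene acetal 4 (not isolated), via boron carboxylate 5 (not isolated)
Conditions: (R,R)-2-bromo-4,5-diphenyl-1,3-bis{[3,5-bis(trifluoromethyl)phenyl]sulfonyl}-1,3,2-diazaborolidine, i-Pr2NEt, CH2Cl2, −78 °C → 4 °C; then H2O work-up
Reagents that add atoms: none
Why: Enantioselective Ireland–Claisen rearrangement: soft enolisation gives the Z(O) boron ketene acetal, which rearranges through a chair with the homoprenyl arm of the E-allyl unit equatorial and the methyl axial, so the C2/C3 relative configuration follows from the two double-bond geometries and the absolute configuration from the C2-symmetric boron ligand.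

Step 3
Reactants: 6 (2S,3S)-2-[(TBS-oxy)methyl]-3-ethenyl-3,7-dimethyloct-6-enoic acid
Product: 7 (2S,3S)-2-[(TBS-oxy)methyl]-3-ethenyl-N-methoxy-N,3,7-trimethyloct-6-enamide
Conditions: MeNH(OMe)·HCl, EDC·HCl, N-methylmorpholine, CH2Cl2, 0 °C → rt
Reagents that add atoms: N,O-dimethylhydroxylamine hydrochloride CNOC.Cl
Why: Carbodiimide amide coupling; the N-methoxy-N-methylamide lets the aldehyde be reached without passing through the 1,3-diol monosilyl ether, in which silyl migration between the two CH2O arms would scramble C2.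

Step 4
Reactants: 7 the N-methoxy-N-methylamide
Product: 8 (2S,3S)-2-[(TBS-oxy)methyl]-3-ethenyl-3,7-dimethyloct-6-enal
Conditions: i-Bu2AlH, THF, −78 °C; then H2O work-up
Reagents that add atoms: none
Why: Hydride reduction of an N-methoxy-N-methylamide stops at the chelated aluminium hemiaminal and should release the aldehyde on work-up without epimerisation of the α-centre at low temperature.

Step 5
Reactants: 8 the 4-pentenal
Product: 9 (2S,3S)-2-[(TBS-oxy)methyl]-3-methyl-3-(4-methylpent-3-en-1-yl)cyclopentan-1-one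
Conditions: [Rh(Ph2PCH2CH2PPh2)]BF4 (5 mol %), CH2Cl2, rt
Reagents that add atoms: none
Why: Intramolecular alkene hydroacylation (acyl C–H oxidative addition, insertion of the vinyl group to a six-membered rhodacycle, reductive elimination) turns the 3,3-disubstituted 4-pentenal into the cyclopentanone; both stereocentres are spectators and the trisubstituted alkene is too hindered to insert.

Step 6
Reactants: 9 the cyclopentanone
Product: 10 tert-butyl({(1S,5S)-5-methyl-5-(4-methylpent-3-en-1-yl)-2-[(trimethylsilyl)oxy]cyclopent-2-en-1-yl}methoxy)dimethylsilane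
Conditions: LiN(i-Pr)2, THF, −78 °C; Me3SiCl, Et3N
Reagents that add atoms: chlorotrimethylsilane C[Si](C)(C)Cl
Why: Kinetic deprotonation should occur at the unhindered ring CH2 and not at the methine flanked by the quaternary carbon, so O-silylation gives the less substituted silyl enol ether regioselectively and leaves the β-silyloxy methine untouched.

Step 7
Reactants: 10 the TMS enol ether
Product: 12 (5S,6S)-2-bromo-6-[(TBS-oxy)methyl]-5-methyl-5-(4-methylpent-3-en-1-yl)cyclohex-2-en-1-one, via dibromocyclopropane 11 (not isolated)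
Conditions: CHBr3, KOt-Bu, pentane, −30 → 0 °C; then toluene, 2,6-lutidine, 80 °C
Reagents that add atoms: bromoform BrC(Br)Br
Why: Dibromocarbene, formed by α-elimination from CHBr3, adds to the most electron-rich π bond, the silyl enol ether, to give the 6,6-dibromo-1-siloxybicyclo[3.1.0]hexane 11; on warming the endo C–Br bond ionises while the cyclopropane opens in a disrotatory electrocyclic manner (cyclopropyl to allyl cation), cleaving the bond shared with the five-membered ring, and loss of Me3SiBr from the siloxyallyl cation gives the 2-bromoenone. The closest known reaction type is the dihalocarbene ring expansion of cyclic silyl enol ethers to 2-halocycloalk-2-enones. The cyclopropane is closed by [2+1] cycloaddition and is only transient; the six-membered ring arises by one-carbon expansion of the cyclopentene, the carbene carbon becoming C2 of the enone (C3a of the target) between the former carbonyl carbon (C7a) and its α-carbon (C4). No stereocentre is created and the two existing centres are not touched, so the facial course of the carbene addition (expected anti to the CH2OTBS group) is irrelevant. The step needs chemoselectivity for the enol ether over the trisubstituted side-chain alkene, secured by the far higher nucleophilicity of the silyl enol ether and by one equivalent of carbene at low temperature, and regioselectivity, which is fixed by the position of the kinetic enol ether double bond.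

Step 8
Reactants: 13 but-3-yn-2-one
Product: 14 2-ethynyl-2-methyl-1,3-dioxolane
Conditions: Me3SiOCH2CH2OSiMe3, Me3SiOTf (cat.), CH2Cl2, −78 °C
Reagents that add atoms: 1,2-bis(trimethylsilyloxy)ethane C[Si](C)(C)OCCO[Si](C)(C)C
Why: Silyl-transfer ketalisation under aprotic conditions protects the ynone carbonyl without conjugate addition to the triple bond.

Step 9
Reactants: 14 2-ethynyl-2-methyl-1,3-dioxolane
Product: 16 2-[(E)-2-iodoethenyl]-2-methyl-1,3-dioxolane, via alkenylzirconocene 15 (not isolated)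
Conditions: Cp2Zr(H)Cl, THF, rt; then I2, 0 °C
Reagents that add atoms: iodine II
Why: Hydrozirconation adds Zr–H syn with zirconium at the terminal carbon, and iodinolysis with retention gives the E-alkenyl iodide.

Step 10
Reactants: 12 the 2-bromoenone; 16 the E-alkenyl iodide
Product: 18 (1R,5S,6S)-2-bromo-6-[(TBS-oxy)methyl]-5-methyl-5-(4-methylpent-3-en-1-yl)-1-[(E)-2-(2-methyl-1,3-dioxolan-2-yl)ethenyl]cyclohex-2-en-1-ol, via alkenyllithium 17 (not isolated)
Conditions: 16, t-BuLi (2 equiv), Et2O, −78 °C; then 12, THF, −78 °C; H2O work-up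
Reagents that add atoms: none
Why: Iodine–lithium exchange with retention gives the E-alkenyllithium, which should add 1,2 to the α-bromoenone carbonyl faster than it exchanges the vinyl bromide; attack anti to the neighbouring CH2OTBS group is expected, but the carbinol centre is removed in the next step, so both epimers converge.

Step 11
Reactants: 18 the tertiary bis-allylic alcohol
Product: 19 (4R,5S)-2-bromo-4-[(TBS-oxy)methyl]-5-methyl-5-(4-methylpent-3-en-1-yl)-3-[(E)-2-(2-methyl-1,3-dioxolan-2-yl)ethenyl]cyclohex-2-en-1-one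
Conditions: (C5H5NH)[CrO3Cl], NaOAc, 4 Å molecular sieves, CH2Cl2, rt
Reagents that add atoms: none
Why: Babler–Dauben oxidative transposition: the chromate ester shifts [3,3] to the ring terminus (less hindered than the side-chain terminus next to the ketal carbon, and leading to the fully conjugated dienone, as in the oxidation of 1-vinylcyclohex-2-enols to 3-vinylcyclohexenones) and is oxidised there; acetate buffer protects the ketal and the silyl ether.

Step 12
Reactants: 19 the bromodienone
Product: 20 (1S,4R,5S)-2-bromo-4-[(TBS-oxy)methyl]-5-methyl-5-(4-methylpent-3-en-1-yl)-3-[(E)-2-(2-methyl-1,3-dioxolan-2-yl)ethenyl]cyclohex-2-en-1-ol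
Conditions: (R)-2-methyl-CBS-oxazaborolidine (20 mol %), catecholborane, toluene, −78 °C
Reagents that add atoms: none
Why: Corey–Bakshi–Shibata reduction, 1,2-selective: the α-bromovinyl arm acts as the large group and the ring CH2 as the small one, so the (R)-catalyst should deliver hydride to the face that gives the (S)-carbinol (OH cis to the C4 arm) under reagent control; catecholborane spares the alkenes and the ketal hides the second carbonyl.

Step 13
Reactants: 20 the 2-bromoallylic alcohol
Product: 21 (1S,4R,5S)-4-[(TBS-oxy)methyl]-2-(hydroxymethyl)-5-methyl-5-(4-methylpent-3-en-1-yl)-3-[(E)-2-(2-methyl-1,3-dioxolan-2-yl)ethenyl]cyclohex-2-en-1-ol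
Conditions: Bu3SnCH2OH, Pd(PPh3)4 (10 mol %), 1,4-dioxane, 90 °C
Reagents that add atoms: (tributylstannyl)methanol CCCC[Sn](CCCC)(CCCC)CO
Why: Stille coupling of the vinyl bromide with the hydroxymethylstannane replaces bromine by CH2OH (C3) on the tetrasubstituted alkene under neutral conditions that leave the free carbinol, ketal and silyl ether alone.

Step 14
Reactants: 21 the diol ketal
Product: 23 1-[(1S,4S,6S,7R)-7-[(TBS-oxy)methyl]-4-hydroxy-6-methyl-6-(4-methylpent-3-en-1-yl)-1,3,4,5,6,7-hexahydro-2-benzofuran-1-yl]propan-2-one, via hydroxy dienone 22 (not isolated)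
Conditions: PPTS, acetone/H2O, rt; then DBU (cat.), CH2Cl2, 0 °C → rt
Reagents that add atoms: water O
Why: Mild hydrolysis of the allylic ketal unmasks the E-dienone, and 5-exo-trig oxa-Michael addition of the primary allylic hydroxyl held cis on the tetrasubstituted alkene closes the 2,5-dihydrofuran; under reversible base catalysis C1 should settle with the 2-oxopropyl group trans to the bulky C7 arm (1,3-repulsion in the cis isomer), while the secondary hydroxyl cannot add without forming a bridgehead alkene and the C7 oxygen is still silylated.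

Step 15
Reactants: 23 the silyl ether
Product: 24 1-[(1S,4S,6S,7R)-4-hydroxy-7-(hydroxymethyl)-6-methyl-6-(4-methylpent-3-en-1-yl)-1,3,4,5,6,7-hexahydro-2-benzofuran-1-yl]propan-2-one
Conditions: HF·pyridine, pyridine/THF, 0 °C → rt
Reagents that add atoms: none
Why: Fluoride cleavage of the primary silyl ether under buffered, non-basic conditions, so that the β-alkoxy ketone does not open by retro-Michael reaction and re-close through the new primary hydroxyl.

Step 16
Reactants: 24 the diol
Product: 25 (1S,4S,6S,7R)-4-hydroxy-6-methyl-6-(4-methylpent-3-en-1-yl)-1-(2-oxopropyl)-1,3,4,5,6,7-hexahydro-2-benzofuran-7-carbaldehyde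
Conditions: TEMPO (cat.), PhI(OAc)2, CH2Cl2, rt
Reagents that add atoms: none
Why: Oxoammonium-mediated oxidation is selective for the primary over the hindered secondary allylic alcohol and is non-basic, which should protect the α-centre of the β,γ-unsaturated aldehyde.

Step 17
Reactants: 25 the aldehyde
Product: 27 potassium trifluoro{(E)-2-[(1S,4S,6S,7R)-4-hydroxy-6-methyl-6-(4-methylpent-3-en-1-yl)-1-(2-oxopropyl)-1,3,4,5,6,7-hexahydro-2-benzofuran-7-yl]ethenyl}borate, via pinacol boronate 26 (not isolated)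
Conditions: CrCl2, LiI, Cl2CHB(pin), THF, rt; then KHF2, MeOH/H2O, rt
Reagents that add atoms: 2-(dichloromethyl)-4,4,5,5-tetramethyl-1,3,2-dioxaborolane ClC(Cl)B1OC(C)(C)C(C)(C)O1; potassium hydrogen difluoride [K+].F.[F-]
Why: Takai–Utimoto olefination with the gem-dichromium boryl reagent is aldehyde-selective (methyl ketone and free hydroxyl tolerated) and E-selective, and KHF2 converts the pinacol boronate into the trifluoroborate.

Step 18
Reactants: 27 the alkenyltrifluoroborate; 28 3-methylbut-2-enoic acid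
Product: 29 CNP0260614.2, (E)-2-[(1S,4S,6S,7R)-4-hydroxy-6-methyl-6-(4-methylpent-3-en-1-yl)-1-(2-oxopropyl)-1,3,4,5,6,7-hexahydro-2-benzofuran-7-yl]ethenyl 3-methylbut-2-enoate
Conditions: CuBr (10 mol %), DMAP, 4 Å molecular sieves, O2 (1 atm), MeCN, 40 °C
Reagents that add atoms: none
Why: Chan–Lam–Evans-type oxidative C–O coupling of an alkenyltrifluoroborate with a carboxylic acid forms the enol ester with retention of the E geometry and without strong base, so the free carbinol, the ketone and the conjugated position of the senecioate double bond should be preserved.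

Compound list (ring positions of 23–29 follow 2-benzofuran numbering)

1 | geraniol, (2E)-3,7-dimethylocta-2,6-dien-1-ol | CC(C)=CCC/C(C)=C/CO | starting material
2 | 3-[(tert-butyldimethylsilyl)oxy]propanoic acid | OC(=O)CCO[Si](C)(C)C(C)(C)C | starting material
3 | (2E)-3,7-dimethylocta-2,6-dien-1-yl 3-(TBS-oxy)propanoate | CC(C)=CCC/C(C)=C/COC(=O)CCO[Si](C)(C)C(C)(C)C | intermediate
4 | boron ketene acetal of 3 with the (R,R)-diazaborolidine, CH2OTBS cis to O–B | CC(C)=CCC/C(C)=C/CO/C(OB1N(S(=O)(=O)c2cc(cc(c2)C(F)(F)F)C(F)(F)F)[C@H](c2ccccc2)[C@@H](c2ccccc2)N1S(=O)(=O)c1cc(cc(c1)C(F)(F)F)C(F)(F)F)=C/CO[Si](C)(C)C(C)(C)C | intermediate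
5 | boron carboxylate of 6 with the (R,R)-diazaborolidine | O=C(OB1N(S(=O)(=O)c2cc(cc(c2)C(F)(F)F)C(F)(F)F)[C@H](c2ccccc2)[C@@H](c2ccccc2)N1S(=O)(=O)c1cc(cc(c1)C(F)(F)F)C(F)(F)F)[C@H](CO[Si](C)(C)C(C)(C)C)[C@@](C)(CCC=C(C)C)C=C | intermediate
6 | (2S,3S)-2-[(TBS-oxy)methyl]-3-ethenyl-3,7-dimethyloct-6-enoic acid | OC(=O)[C@H](CO[Si](C)(C)C(C)(C)C)[C@@](C)(CCC=C(C)C)C=C | intermediate
7 | (2S,3S)-2-[(TBS-oxy)methyl]-3-ethenyl-N-methoxy-N,3,7-trimethyloct-6-enamide | CON(C)C(=O)[C@H](CO[Si](C)(C)C(C)(C)C)[C@@](C)(CCC=C(C)C)C=C | intermediate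
8 | (2S,3S)-2-[(TBS-oxy)methyl]-3-ethenyl-3,7-dimethyloct-6-enal | O=C[C@H](CO[Si](C)(C)C(C)(C)C)[C@@](C)(CCC=C(C)C)C=C | intermediate
9 | (2S,3S)-2-[(TBS-oxy)methyl]-3-methyl-3-(4-methylpent-3-en-1-yl)cyclopentan-1-one | O=C1[C@H](CO[Si](C)(C)C(C)(C)C)[C@@](C)(CCC=C(C)C)CC1 | intermediate
10 | tert-butyl({(1S,5S)-5-methyl-5-(4-methylpent-3-en-1-yl)-2-[(trimethylsilyl)oxy]cyclopent-2-en-1-yl}methoxy)dimethylsilane | C[Si](C)(C)OC1=CC[C@](C)(CCC=C(C)C)[C@H]1CO[Si](C)(C)C(C)(C)C | intermediate
11 | 6,6-dibromo-1-(trimethylsilyloxy)bicyclo[3.1.0]hexane from 10, CBr2 bridge anti to the CH2OTBS group | C[Si](C)(C)O[C@]12[C@H](CO[Si](C)(C)C(C)(C)C)[C@@](C)(CCC=C(C)C)C[C@H]1C2(Br)Br | intermediate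
12 | (5S,6S)-2-bromo-6-[(TBS-oxy)methyl]-5-methyl-5-(4-methylpent-3-en-1-yl)cyclohex-2-en-1-one | O=C1C(Br)=CC[C@](C)(CCC=C(C)C)[C@H]1CO[Si](C)(C)C(C)(C)C | intermediate
13 | but-3-yn-2-one | CC(=O)C#C | starting material
14 | 2-ethynyl-2-methyl-1,3-dioxolane | CC1(C#C)OCCO1 | intermediate
15 | chlorobis(cyclopentadienyl)[(E)-2-(2-methyl-1,3-dioxolan-2-yl)ethenyl]zirconium | CC1(/C=C/[Zr](Cl)(C2C=CC=C2)C2C=CC=C2)OCCO1 | intermediate
16 | 2-[(E)-2-iodoethenyl]-2-methyl-1,3-dioxolane | CC1(/C=C/I)OCCO1 | intermediate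
17 | [(E)-2-(2-methyl-1,3-dioxolan-2-yl)ethenyl]lithium | CC1(/C=C/[Li])OCCO1 | intermediate
18 | (1R,5S,6S)-2-bromo-6-[(TBS-oxy)methyl]-5-methyl-5-(4-methylpent-3-en-1-yl)-1-[(E)-2-(2-methyl-1,3-dioxolan-2-yl)ethenyl]cyclohex-2-en-1-ol | O[C@@]1(/C=C/C2(C)OCCO2)C(Br)=CC[C@](C)(CCC=C(C)C)[C@H]1CO[Si](C)(C)C(C)(C)C | intermediate
19 | (4R,5S)-2-bromo-4-[(TBS-oxy)methyl]-5-methyl-5-(4-methylpent-3-en-1-yl)-3-[(E)-2-(2-methyl-1,3-dioxolan-2-yl)ethenyl]cyclohex-2-en-1-one | O=C1C[C@](C)(CCC=C(C)C)[C@@H](CO[Si](C)(C)C(C)(C)C)C(/C=C/C2(C)OCCO2)=C1Br | intermediate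
20 | (1S,4R,5S)-2-bromo-4-[(TBS-oxy)methyl]-5-methyl-5-(4-methylpent-3-en-1-yl)-3-[(E)-2-(2-methyl-1,3-dioxolan-2-yl)ethenyl]cyclohex-2-en-1-ol | O[C@H]1C[C@](C)(CCC=C(C)C)[C@@H](CO[Si](C)(C)C(C)(C)C)C(/C=C/C2(C)OCCO2)=C1Br | intermediate
21 | (1S,4R,5S)-4-[(TBS-oxy)methyl]-2-(hydroxymethyl)-5-methyl-5-(4-methylpent-3-en-1-yl)-3-[(E)-2-(2-methyl-1,3-dioxolan-2-yl)ethenyl]cyclohex-2-en-1-ol | O[C@H]1C[C@](C)(CCC=C(C)C)[C@@H](CO[Si](C)(C)C(C)(C)C)C(/C=C/C2(C)OCCO2)=C1CO | intermediate
22 | (3E)-4-[(3S,5S,6R)-6-[(TBS-oxy)methyl]-3-hydroxy-2-(hydroxymethyl)-5-methyl-5-(4-methylpent-3-en-1-yl)cyclohex-1-en-1-yl]but-3-en-2-one | O[C@H]1C[C@](C)(CCC=C(C)C)[C@@H](CO[Si](C)(C)C(C)(C)C)C(/C=C/C(C)=O)=C1CO | intermediate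
23 | 1-[(1S,4S,6S,7R)-7-[(TBS-oxy)methyl]-4-hydroxy-6-methyl-6-(4-methylpent-3-en-1-yl)-1,3,4,5,6,7-hexahydro-2-benzofuran-1-yl]propan-2-one | CC(=O)C[C@@H]1OCC2=C1[C@H](CO[Si](C)(C)C(C)(C)C)[C@@](C)(CCC=C(C)C)C[C@@H]2O | intermediate
24 | 1-[(1S,4S,6S,7R)-4-hydroxy-7-(hydroxymethyl)-6-methyl-6-(4-methylpent-3-en-1-yl)-1,3,4,5,6,7-hexahydro-2-benzofuran-1-yl]propan-2-one | CC(=O)C[C@@H]1OCC2=C1[C@H](CO)[C@@](C)(CCC=C(C)C)C[C@@H]2O | intermediate
25 | (1S,4S,6S,7R)-4-hydroxy-6-methyl-6-(4-methylpent-3-en-1-yl)-1-(2-oxopropyl)-1,3,4,5,6,7-hexahydro-2-benzofuran-7-carbaldehyde | CC(=O)C[C@@H]1OCC2=C1[C@H](C=O)[C@@](C)(CCC=C(C)C)C[C@@H]2O | intermediate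
26 | 1-[(1S,4S,6S,7R)-4-hydroxy-6-methyl-6-(4-methylpent-3-en-1-yl)-7-[(E)-2-(pinacolatoboryl)ethenyl]-1,3,4,5,6,7-hexahydro-2-benzofuran-1-yl]propan-2-one | CC(=O)C[C@@H]1OCC2=C1[C@H](/C=C/B3OC(C)(C)C(C)(C)O3)[C@@](C)(CCC=C(C)C)C[C@@H]2O | intermediate
27 | potassium (E)-alkenyltrifluoroborate corresponding to 26 | CC(=O)C[C@@H]1OCC2=C1[C@H](/C=C/[B-](F)(F)F)[C@@](C)(CCC=C(C)C)C[C@@H]2O.[K+] | intermediate
28 | 3-methylbut-2-enoic acid | CC(C)=CC(O)=O | starting material
29 | CNP0260614.2, (E)-2-[(1S,4S,6S,7R)-4-hydroxy-6-methyl-6-(4-methylpent-3-en-1-yl)-1-(2-oxopropyl)-1,3,4,5,6,7-hexahydro-2-benzofuran-7-yl]ethenyl 3-methylbut-2-enoate | CC(=O)C[C@@H]1OCC2=C1[C@H](/C=C/OC(=O)C=C(C)C)[C@@](C)(CCC=C(C)C)C[C@@H]2O | target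

Total step count: 18. Longest linear sequence: 16 (steps 1–7 and 10–18; steps 8–9 make the alkenyl iodide for step 10).

Steps most likely to fail

Step 2. What may go wrong: incomplete control of the ketene acetal geometry or of the facial sense, and a slow rearrangement at the fully substituted allyl terminus during which the silyl ether is lost. Fallback: setting out from 3, a classical Ireland–Claisen rearrangement (LiN(i-Pr)2, Me3SiCl, THF/DMPU, −78 °C → rt) would pass through the silyl ketene acetal F1 and give, after hydrolysis, the racemic acid, that is 6 together with its enantiomer F2. The wanted enantiomer would be taken out as the crystalline 1-phenylethylammonium salt F3, using the amine enantiomer that gives the less soluble salt with 6, and freed with dilute acid, coming back to the route at 6. Here diastereocontrol comes from the chair and enantiopurity from resolution instead of reagent control.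

Step 7. What may go wrong: competing addition of the carbene to the trisubstituted side-chain alkene, or cleavage of the enol ether by the alkoxide before cyclopropanation. Fallback: setting out from 9, the ring would be enlarged with a nucleophilic diazoalkane, which only attacks the carbonyl group. Me3SiCHN2 with BF3·OEt2 (CH2Cl2, −78 °C), with migration of the less substituted CH2, would give the α-silyl ketone F4, and protodesilylation on mild acidic work-up the cyclohexanone F5. Dehydrogenation on the unhindered side (IBX, DMSO, 65 °C) would give the cyclohexenone F6, and nucleophilic epoxidation (H2O2, NaOH, MeOH, 0 °C) the epoxy ketone F7. Bromide opening at the α-carbon and dehydration (LiBr, AcOH, THF) would then come back to the route at 12.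

Step 13. What may go wrong: slow oxidative addition and transmetalation at the hindered tetrasubstituted vinyl bromide, so that protodebromination or destannylation wins over coupling. Fallback: setting out from 20, deprotonation (MeLi, 1 equiv) and bromine–lithium exchange (t-BuLi, 2 equiv, THF, −78 °C) would give the dilithio species F8. Trapping with monomeric formaldehyde would come back to the route at 21 by a polar C–C bond formation instead of a cross-coupling.

Further compounds

F1 | step 2 | trimethylsilyl ketene acetal of 3, O-silyl cis to CH2OTBS | CC(C)=CCC/C(C)=C/CO/C(O[Si](C)(C)C)=C/CO[Si](C)(C)C(C)(C)C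
F2 | step 2 | (2R,3R)-2-[(TBS-oxy)methyl]-3-ethenyl-3,7-dimethyloct-6-enoic acid, enantiomer of 6 | OC(=O)[C@@H](CO[Si](C)(C)C(C)(C)C)[C@](C)(CCC=C(C)C)C=C
F3 | step 2 | 1-phenylethylammonium salt of 6, amine stereocentre left unspecified in the SMILES | [O-]C(=O)[C@H](CO[Si](C)(C)C(C)(C)C)[C@@](C)(CCC=C(C)C)C=C.CC([NH3+])c1ccccc1
F4 | step 7 | (2S,3S)-2-[(TBS-oxy)methyl]-3-methyl-3-(4-methylpent-3-en-1-yl)-6-(trimethylsilyl)cyclohexan-1-one, both epimers at C6 | O=C1C([Si](C)(C)C)CC[C@](C)(CCC=C(C)C)[C@H]1CO[Si](C)(C)C(C)(C)C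
F5 | step 7 | ring-homologated cyclohexanone, 2-[(TBS-oxy)methyl]-3-methyl-3-(4-methylpent-3-en-1-yl)cyclohexan-1-one with the configuration of 9 | O=C1CCC[C@](C)(CCC=C(C)C)[C@H]1CO[Si](C)(C)C(C)(C)C
F6 | step 7 | (5S,6S)-6-[(TBS-oxy)methyl]-5-methyl-5-(4-methylpent-3-en-1-yl)cyclohex-2-en-1-one | O=C1C=CC[C@](C)(CCC=C(C)C)[C@H]1CO[Si](C)(C)C(C)(C)C
F7 | step 7 | 2,3-epoxide of F6, oxirane anti to the CH2OTBS group | O=C1[C@@H]2O[C@@H]2C[C@](C)(CCC=C(C)C)[C@H]1CO[Si](C)(C)C(C)(C)C
F8 | step 13 | O,C-dilithio derivative of 20, lithium alkoxide and 2-lithioalkene | [Li]O[C@H]1C[C@](C)(CCC=C(C)C)[C@@H](CO[Si](C)(C)C(C)(C)C)C(/C=C/C2(C)OCCO2)=C1[Li]
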